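## Retrosynthetic overview
1. The butenolide is the only ring that is built, and it is built last. An α-hydroxy ketone (C4-OH, C3=O, C25-OSi) reacts with Ph3P=C=C=O by O-acylation and intramolecular Wittig closure. The trimethylcyclohexene ring is bought intact in dihydro-β-ionone.
2. The hydroxy ketone is unmasked from a C3/C25 acetonide and a C4 PMB ether, after the C24 ester has been reduced.
3. The key disconnection is C6–C7. The E-C6=C7 enoate comes from anti elimination of a syn aldol, made by a boron aldol between an N-acyl oxazolidinone (fragment A: ring, C7–C13, C24) and a β-PMB-oxy aldehyde (fragment B: C3–C6, C25).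
4. Fragment A: dihydro-β-ionone → terminal alkyne → syn carboalumination/iodination (E-C10=C11) → Negishi coupling with BrZn(CH2)3CO2Et → acid → imide.
5. Fragment B: (R)-solketal → (S)-glyceraldehyde acetonide → matched Brown allylation (sets C4, the only stereocentre) → PMB ether → oxidative alkene cleavage.

Position labels: C1 lactone C=O, C2 =CH, C3 =C bearing C25H2OH, C4 stereocentre, C5 CH2, C6=C7 with C24H2OH on C7, C8, C9, C10=C11(CH3), C12, C13, then the ring.

Assumption: species that differ from a numbered compound only by deprotonation (lithium or sodium enolates, alkoxides, acetylides, carboxylates) are not numbered separately.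

## Fragment A

Step 1
Reactants: 1 dihydro-β-ionone [4-(2,6,6-trimethylcyclohex-1-en-1-yl)butan-2-one]
Product: 3 2-(but-3-yn-1-yl)-1,3,3-trimethylcyclohex-1-ene, via enol phosphate 2 (not isolated)
Conditions: LiN(iPr)2 (1.05 equiv), THF, −78 °C; ClP(O)(OEt)2, −78 °C → rt; LiN(iPr)2 (2.3 equiv), −78 °C → rt; H2O
Reagents that add atoms: none
Why: Kinetic deprotonation at the methyl group and O-phosphorylation give the terminal enol phosphate, and base-induced β-elimination of diethyl phosphate then delivers the terminal alkyne (Negishi methyl ketone to alkyne conversion) while the tetrasubstituted ring alkene stays inert.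

Step 2
Reactants: 3 2-(but-3-yn-1-yl)-1,3,3-trimethylcyclohex-1-ene
Product: 5 2-[(3E)-4-iodo-3-methylbut-3-en-1-yl]-1,3,3-trimethylcyclohex-1-ene, via vinylalane 4 (not isolated)
Conditions: Me3Al (2.5 equiv), Cp2ZrCl2 (0.25 equiv), CH2Cl2, 0 °C → rt; I2 in THF, −30 → 0 °C
Reagents that add atoms: trimethylaluminium, C[Al](C)C; iodine, [I][I]
Why: Zirconium-catalysed Negishi carboalumination adds CH3 and Al syn across the alkyne with Al at the terminus, and iodinolysis with retention fixes the E-C10=C11 alkene (>98% E).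

Step 3
Reactants: 5 2-[(3E)-4-iodo-3-methylbut-3-en-1-yl]-1,3,3-trimethylcyclohex-1-ene; 6 (4-ethoxy-4-oxobutyl)zinc bromide (0.5 M in THF)
Product: 7 ethyl (5E)-6-methyl-8-(2,6,6-trimethylcyclohex-1-en-1-yl)oct-5-enoate
Conditions: PdCl2(dppf) (3 mol %), THF, rt → 45 °C
Reagents that add atoms: none
Why: In this Negishi cross-coupling, oxidative addition to zerovalent palladium, transmetalation from zinc and reductive elimination all go with retention, so the E alkene is carried over and the ester survives the mild organozinc.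

Step 4
Reactants: 7 ethyl (5E)-6-methyl-8-(2,6,6-trimethylcyclohex-1-en-1-yl)oct-5-enoate
Product: 8 (5E)-6-methyl-8-(2,6,6-trimethylcyclohex-1-en-1-yl)oct-5-enoic acid
Conditions: LiOH, THF/MeOH/H2O, rt; 1 M HCl to pH 3
Reagents that add atoms: lithium hydroxide, [Li+].[OH-]
Why: This is a plain saponification of an unhindered ester, and nothing else in the molecule is base-sensitive.

Step 5
Reactants: 8 (5E)-6-methyl-8-(2,6,6-trimethylcyclohex-1-en-1-yl)oct-5-enoic acid; 9 (4S)-4-benzyl-1,3-oxazolidin-2-one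
Product: 11 (4S)-4-benzyl-3-[(5E)-6-methyl-8-(2,6,6-trimethylcyclohex-1-en-1-yl)oct-5-enoyl]-1,3-oxazolidin-2-one, via mixed pivalic anhydride 10 (not isolated)
Conditions: PivCl, Et3N, THF, −20 °C; LiCl, 9, −20 °C → rt
Reagents that add atoms: none
Why: In this mixed-anhydride N-acylation the LiCl-activated oxazolidinone attacks the unhindered carbonyl of the pivalic anhydride, and no strong base is needed.

## Fragment B

Step 6
Reactants: 12 (R)-solketal {[(4R)-2,2-dimethyl-1,3-dioxolan-4-yl]methanol}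
Product: 14 (4S)-2,2-dimethyl-1,3-dioxolane-4-carbaldehyde, via alkoxysulfonium chloride 13 (not isolated)
Conditions: (COCl)2, DMSO, CH2Cl2, −78 °C; 12; Et3N, −78 → 0 °C; short-path distillation, used at once
Reagents that add atoms: none
Why: Swern oxidation stops cleanly at the aldehyde at low temperature without epimerising the α-alkoxy centre; the descriptor changes from R to S only because the CIP ranking changes.

Step 7
Reactants: 14 (4S)-2,2-dimethyl-1,3-dioxolane-4-carbaldehyde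
Product: 16 (1R)-1-[(4S)-2,2-dimethyl-1,3-dioxolan-4-yl]but-3-en-1-ol, via borinate ester 15 (not isolated)
Conditions: (+)-Ipc2BOMe [from (−)-α-pinene], allylMgBr, Et2O, 0 °C → rt; 14, −78 °C; 3 M NaOH, 30% H2O2, rt
Reagents that add atoms: allylmagnesium bromide, C=CC[Mg]Br
Why: Brown asymmetric allylboration (carbonyl allylation) runs through a closed chair transition state in which the (−)-α-pinene-derived reagent and the anti (Felkin) preference of the (S)-aldehyde are matched, so the carbinol centre (future C4) is set as R with dr ≥ 95:5.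

Step 8
Reactants: 16 (1R)-1-[(4S)-2,2-dimethyl-1,3-dioxolan-4-yl]but-3-en-1-ol
Product: 17 (4S)-4-{(1R)-1-[(4-methoxybenzyl)oxy]but-3-en-1-yl}-2,2-dimethyl-1,3-dioxolane
Conditions: NaH, PMBCl, Bu4NI (cat.), DMF, 0 °C → rt
Reagents that add atoms: 4-methoxybenzyl chloride, COc1ccc(CCl)cc1
Why: Williamson etherification at oxygen leaves the C–O stereocentre and the base-stable acetonide untouched.

Step 9
Reactants: 17 (4S)-4-{(1R)-1-[(4-methoxybenzyl)oxy]but-3-en-1-yl}-2,2-dimethyl-1,3-dioxolane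
Product: 19 (3R)-3-[(4S)-2,2-dimethyl-1,3-dioxolan-4-yl]-3-[(4-methoxybenzyl)oxy]propanal, via vicinal diol 18 (not isolated)
Conditions: OsO4 (2 mol %), NaIO4 (4 equiv), 2,6-lutidine (2 equiv), dioxane/H2O 3:1, rt; used without storage
Reagents that add atoms: osmium tetroxide, O=[Os](=O)(=O)=O; sodium periodate, [Na+].[O-]I(=O)(=O)=O
Why: Lemieux–Johnson cleavage of the only alkene spares the electron-rich PMB ring that ozone could attack, and lutidine suppresses over-oxidation and β-elimination.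

## Coupling and endgame

Step 10
Reactants: 11 (4S)-4-benzyl-3-[(5E)-6-methyl-8-(2,6,6-trimethylcyclohex-1-en-1-yl)oct-5-enoyl]-1,3-oxazolidin-2-one; 19 (3R)-3-[(4S)-2,2-dimethyl-1,3-dioxolan-4-yl]-3-[(4-methoxybenzyl)oxy]propanal
Product: 22 (4S)-4-benzyl-3-{(2S,3R,5R)-5-[(4S)-2,2-dimethyl-1,3-dioxolan-4-yl]-3-hydroxy-5-[(4-methoxybenzyl)oxy]-2-[(3E)-4-methyl-6-(2,6,6-trimethylcyclohex-1-en-1-yl)hex-3-en-1-yl]pentanoyl}-1,3-oxazolidin-2-one, via Z-boron enolate 20 (not isolated), via boron aldolate 21 (not isolated)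
Conditions: Bu2BOTf (1.15 equiv), Et3N (1.3 equiv), CH2Cl2, −78 → 0 °C; 19, −78 → 0 °C; pH 7 buffer, MeOH, 30% H2O2, 0 °C
Reagents that add atoms: none
Why: In this Evans boron aldol the Z-dibutylboron enolate adds through a Zimmerman–Traxler chair on the face left open by the benzyl group, which forges C6–C7 between fragments A and B and gives only the 2,3-syn (2S,3R) adduct that the later anti elimination turns into the E alkene.

Step 11
Reactants: 22 syn-aldol imide
Product: 23 methyl (2S,3R,5R)-5-[(4S)-2,2-dimethyl-1,3-dioxolan-4-yl]-3-hydroxy-5-[(4-methoxybenzyl)oxy]-2-[(3E)-4-methyl-6-(2,6,6-trimethylcyclohex-1-en-1-yl)hex-3-en-1-yl]pentanoate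
Conditions: NaOMe (1.1 equiv), MeOH/CH2Cl2, −10 → 0 °C, 20 min; AcOH quench
Reagents that add atoms: sodium methoxide, [Na+].[O-]C
Why: Methoxide attacks the more electrophilic exocyclic imide carbonyl (transesterification), and the short cold contact avoids retro-aldol and α-epimerisation while the auxiliary is recovered.

Step 12
Reactants: 23 β-hydroxy methyl ester
Product: 24 methyl (2S,3R,5R)-5-[(4S)-2,2-dimethyl-1,3-dioxolan-4-yl]-5-[(4-methoxybenzyl)oxy]-3-(methylsulfonyloxy)-2-[(3E)-4-methyl-6-(2,6,6-trimethylcyclohex-1-en-1-yl)hex-3-en-1-yl]pentanoate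
Conditions: MsCl, Et3N, CH2Cl2, 0 °C
Reagents that add atoms: methanesulfonyl chloride, CS(=O)(=O)Cl
Why: O-Sulfonylation of the only free hydroxyl goes with retention at carbon and installs the leaving group.

Step 13
Reactants: 24 syn β-mesyloxy ester
Product: 25 methyl (2E,5R)-5-[(4S)-2,2-dimethyl-1,3-dioxolan-4-yl]-5-[(4-methoxybenzyl)oxy]-2-[(3E)-4-methyl-6-(2,6,6-trimethylcyclohex-1-en-1-yl)hex-3-en-1-yl]pent-2-enoate
Conditions: DBU (3 equiv), toluene, rt → 40 °C
Reagents that add atoms: none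
Why: In the syn mesylate the acidic α-H and the mesylate are antiperiplanar in the conformer that places CO2Me and C5 trans, and the competing E1cB path also favours that isomer, so this aldol dehydration gives the (E)-enoate.

Step 14
Reactants: 25 (E)-enoate
Product: 26 (2E,5R)-5-[(4S)-2,2-dimethyl-1,3-dioxolan-4-yl]-5-[(4-methoxybenzyl)oxy]-2-[(3E)-4-methyl-6-(2,6,6-trimethylcyclohex-1-en-1-yl)hex-3-en-1-yl]pent-2-en-1-ol
Conditions: iBu2AlH (2.5 equiv), CH2Cl2, −78 °C; aq potassium sodium tartrate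
Reagents that add atoms: none
Why: DIBAL-H reduces the enoate 1,2 to the allylic alcohol without touching alkene geometry, PMB ether or acetonide, and it is done before any lactone is present.

Step 15
Reactants: 26 allylic alcohol acetonide
Product: 27 (2S,3R,5E,9E)-6-(hydroxymethyl)-3-[(4-methoxybenzyl)oxy]-10-methyl-12-(2,6,6-trimethylcyclohex-1-en-1-yl)dodeca-5,9-diene-1,2-diol
Conditions: AcOH/H2O 4:1, 40 °C
Reagents that add atoms: none
Why: Mild acetal hydrolysis removes the terminal acetonide, while the PMB ether, the allylic alcohol and the alkyl-substituted alkenes tolerate aqueous acetic acid.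

Step 16
Reactants: 27 triol
Product: 28 (2S,3R,5E,9E)-1-[(tert-butyldiphenylsilyl)oxy]-6-{[(tert-butyldiphenylsilyl)oxy]methyl}-3-[(4-methoxybenzyl)oxy]-10-methyl-12-(2,6,6-trimethylcyclohex-1-en-1-yl)dodeca-5,9-dien-2-ol
Conditions: TBDPSCl (2.1 equiv), imidazole, CH2Cl2/DMF, 0 °C
Reagents that add atoms: tert-butyldiphenylsilyl chloride, CC(C)(C)[Si](Cl)(c1ccccc1)c1ccccc1
Why: The bulky silyl chloride reacts only with the two primary hydroxyls (C24, C25) and leaves the flanked secondary C3-OH free for oxidation (selective silylation).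

Step 17
Reactants: 28 bis-silyl ether alcohol
Product: 29 (3R,5E,9E)-1-[(tert-butyldiphenylsilyl)oxy]-6-{[(tert-butyldiphenylsilyl)oxy]methyl}-3-[(4-methoxybenzyl)oxy]-10-methyl-12-(2,6,6-trimethylcyclohex-1-en-1-yl)dodeca-5,9-dien-2-one
Conditions: Dess–Martin periodinane, CH2Cl2, 0 °C → rt
Reagents that add atoms: none
Why: Dess–Martin oxidation of the single free alcohol is near neutral, so the adjacent C4 centre is not epimerised, and the now superfluous C3 stereocentre is erased.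

Step 18
Reactants: 29 PMB-protected ketone
Product: 30 (3R,5E,9E)-1-[(tert-butyldiphenylsilyl)oxy]-6-{[(tert-butyldiphenylsilyl)oxy]methyl}-3-hydroxy-10-methyl-12-(2,6,6-trimethylcyclohex-1-en-1-yl)dodeca-5,9-dien-2-one
Conditions: DDQ (1.3 equiv), CH2Cl2/pH 7 buffer 10:1, 0 °C; used directly
Reagents that add atoms: none
Why: Oxidative PMB cleavage (benzylic hydride abstraction, then hydrolysis) is orthogonal to the silyl ethers and runs under buffered neutral conditions that keep the α-hydroxy ketone configurationally intact.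

Step 19
Reactants: 30 α-hydroxy ketone
Product: 32 (5R)-4-{[(tert-butyldiphenylsilyl)oxy]methyl}-5-[(2E,6E)-3-{[(tert-butyldiphenylsilyl)oxy]methyl}-7-methyl-9-(2,6,6-trimethylcyclohex-1-en-1-yl)nona-2,6-dien-1-yl]furan-2(5H)-one, via ester ylide 31 (not isolated)
Conditions: Ph3P=C=C=O (1.3 equiv), toluene (0.02 M), 90 °C
Reagents that add atoms: (triphenylphosphoranylidene)ketene, O=C=C=P(c1ccccc1)(c1ccccc1)c1ccccc1
Why: In this Bestmann ylide annulation the C4-OH adds to the cumulated ylide to give a stabilised ester ylide, and its intramolecular Wittig reaction with the C3 ketone closes the butenolide without external base, so C4 stays R because its C–O bond is never broken.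

Step 20
Reactants: 32 bis-silyl butenolide
Product: 33 (6E)-neomanoalide {(5R)-4-(hydroxymethyl)-5-[(2E,6E)-3-(hydroxymethyl)-7-methyl-9-(2,6,6-trimethylcyclohex-1-en-1-yl)nona-2,6-dien-1-yl]furan-2(5H)-one}
Conditions: HF·pyridine, pyridine, THF, 0 °C → rt
Reagents that add atoms: none
Why: Fluoride-driven desilylation in a weakly acidic medium removes both primary TBDPS groups and avoids the basic conditions that could racemise the γ-position of the butenolide.

## Compound list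
1 | dihydro-β-ionone, 4-(2,6,6-trimethylcyclohex-1-en-1-yl)butan-2-one | CC(=O)CCC1=C(C)CCCC1(C)C | starting material
2 | diethyl 4-(2,6,6-trimethylcyclohex-1-en-1-yl)but-1-en-2-yl phosphate | C=C(CCC1=C(C)CCCC1(C)C)OP(=O)(OCC)OCC | intermediate
3 | 2-(but-3-yn-1-yl)-1,3,3-trimethylcyclohex-1-ene | C#CCCC1=C(C)CCCC1(C)C | intermediate
4 | dimethyl[(1E)-2-methyl-4-(2,6,6-trimethylcyclohex-1-en-1-yl)but-1-en-1-yl]aluminium | C[Al](C)/C=C(\C)CCC1=C(C)CCCC1(C)C | intermediate
5 | 2-[(3E)-4-iodo-3-methylbut-3-en-1-yl]-1,3,3-trimethylcyclohex-1-ene | CC1=C(CC/C(C)=C/I)C(C)(C)CCC1 | intermediate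
6 | (4-ethoxy-4-oxobutyl)zinc bromide | CCOC(=O)CCC[Zn]Br | starting material
7 | ethyl (5E)-6-methyl-8-(2,6,6-trimethylcyclohex-1-en-1-yl)oct-5-enoate | CCOC(=O)CCC/C=C(\C)CCC1=C(C)CCCC1(C)C | intermediate
8 | (5E)-6-methyl-8-(2,6,6-trimethylcyclohex-1-en-1-yl)oct-5-enoic acid | OC(=O)CCC/C=C(\C)CCC1=C(C)CCCC1(C)C | intermediate
9 | (4S)-4-benzyl-1,3-oxazolidin-2-one | O=C1N[C@@H](Cc2ccccc2)CO1 | starting material
10 | mixed anhydride of 8 and pivalic acid | CC(C)(C)C(=O)OC(=O)CCC/C=C(\C)CCC1=C(C)CCCC1(C)C | intermediate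
11 | (4S)-4-benzyl-3-[(5E)-6-methyl-8-(2,6,6-trimethylcyclohex-1-en-1-yl)oct-5-enoyl]-1,3-oxazolidin-2-one | O=C1OC[C@H](Cc2ccccc2)N1C(=O)CCC/C=C(\C)CCC3=C(C)CCCC3(C)C | intermediate
12 | (R)-solketal, [(4R)-2,2-dimethyl-1,3-dioxolan-4-yl]methanol | OC[C@@H]1COC(C)(C)O1 | starting material
13 | {[(4S)-2,2-dimethyl-1,3-dioxolan-4-yl]methoxy}dimethylsulfonium chloride | C[S+](C)OC[C@@H]1COC(C)(C)O1.[Cl-] | intermediate
14 | (4S)-2,2-dimethyl-1,3-dioxolane-4-carbaldehyde | O=C[C@@H]1COC(C)(C)O1 | intermediate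
15 | diisopinocampheylborinate of 16 | C=CC[C@@H](OB([C@H]2C[C@H]3C[C@@H]([C@@H]2C)C3(C)C)[C@H]4C[C@H]5C[C@@H]([C@@H]4C)C5(C)C)[C@@H]1COC(C)(C)O1 | intermediate
16 | (1R)-1-[(4S)-2,2-dimethyl-1,3-dioxolan-4-yl]but-3-en-1-ol (anti) | C=CC[C@@H](O)[C@@H]1COC(C)(C)O1 | intermediate
17 | (4S)-4-{(1R)-1-[(4-methoxybenzyl)oxy]but-3-en-1-yl}-2,2-dimethyl-1,3-dioxolane | C=CC[C@@H](OCc1ccc(OC)cc1)[C@@H]2COC(C)(C)O2 | intermediate
18 | (4R)-4-[(4S)-2,2-dimethyl-1,3-dioxolan-4-yl]-4-[(4-methoxybenzyl)oxy]butane-1,2-diol (both C2 epimers) | OCC(O)C[C@@H](OCc1ccc(OC)cc1)[C@@H]2COC(C)(C)O2 | intermediate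
19 | (3R)-3-[(4S)-2,2-dimethyl-1,3-dioxolan-4-yl]-3-[(4-methoxybenzyl)oxy]propanal | O=CC[C@@H](OCc1ccc(OC)cc1)[C@@H]2COC(C)(C)O2 | intermediate
20 | Z-dibutylboron enolate of 11 | CCCCB(CCCC)O/C(=C\CC/C=C(\C)CCC1=C(C)CCCC1(C)C)N2[C@@H](Cc3ccccc3)COC2=O | intermediate
21 | dibutylboron aldolate of 22 | O=C1OC[C@H](Cc2ccccc2)N1C(=O)[C@@H](CC/C=C(\C)CCC3=C(C)CCCC3(C)C)[C@H](OB(CCCC)CCCC)C[C@@H](OCc4ccc(OC)cc4)[C@@H]5COC(C)(C)O5 | intermediate
22 | (2S,3R)-syn aldol imide (full name in step 10) | O=C1OC[C@H](Cc2ccccc2)N1C(=O)[C@@H](CC/C=C(\C)CCC3=C(C)CCCC3(C)C)[C@H](O)C[C@@H](OCc4ccc(OC)cc4)[C@@H]5COC(C)(C)O5 | intermediate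
23 | (2S,3R,5R) β-hydroxy methyl ester (full name in step 11) | COC(=O)[C@@H](CC/C=C(\C)CCC1=C(C)CCCC1(C)C)[C@H](O)C[C@@H](OCc2ccc(OC)cc2)[C@@H]3COC(C)(C)O3 | intermediate
24 | (2S,3R,5R) β-mesyloxy methyl ester (full name in step 12) | COC(=O)[C@@H](CC/C=C(\C)CCC1=C(C)CCCC1(C)C)[C@H](OS(C)(=O)=O)C[C@@H](OCc2ccc(OC)cc2)[C@@H]3COC(C)(C)O3 | intermediate
25 | (2E,5R) methyl enoate (full name in step 13) | COC(=O)/C(CC/C=C(\C)CCC1=C(C)CCCC1(C)C)=C/C[C@@H](OCc2ccc(OC)cc2)[C@@H]3COC(C)(C)O3 | intermediate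
26 | (2E,5R) allylic alcohol (full name in step 14) | OC/C(CC/C=C(\C)CCC1=C(C)CCCC1(C)C)=C/C[C@@H](OCc2ccc(OC)cc2)[C@@H]3COC(C)(C)O3 | intermediate
27 | (2S,3R,5E,9E)-6-(hydroxymethyl)-3-[(4-methoxybenzyl)oxy]-10-methyl-12-(2,6,6-trimethylcyclohex-1-en-1-yl)dodeca-5,9-diene-1,2-diol | OC/C(CC/C=C(\C)CCC1=C(C)CCCC1(C)C)=C/C[C@@H](OCc2ccc(OC)cc2)[C@@H](O)CO | intermediate
28 | (2S,3R,5E,9E) C24,C25-bis-TBDPS ether with free C3-OH (full name in step 16) | CC(C)(C)[Si](c1ccccc1)(c2ccccc2)OC/C(CC/C=C(\C)CCC3=C(C)CCCC3(C)C)=C/C[C@@H](OCc4ccc(OC)cc4)[C@@H](O)CO[Si](c5ccccc5)(c6ccccc6)C(C)(C)C | intermediate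
29 | (3R,5E,9E) C3 ketone, C4 PMB ether (full name in step 17) | CC(C)(C)[Si](c1ccccc1)(c2ccccc2)OC/C(CC/C=C(\C)CCC3=C(C)CCCC3(C)C)=C/C[C@@H](OCc4ccc(OC)cc4)C(=O)CO[Si](c5ccccc5)(c6ccccc6)C(C)(C)C | intermediate
30 | (3R,5E,9E) α-hydroxy ketone (full name in step 18) | CC(C)(C)[Si](c1ccccc1)(c2ccccc2)OC/C(CC/C=C(\C)CCC3=C(C)CCCC3(C)C)=C/C[C@@H](O)C(=O)CO[Si](c4ccccc4)(c5ccccc5)C(C)(C)C | intermediate
31 | (triphenylphosphoranylidene)acetate ester of 30 | CC(C)(C)[Si](c1ccccc1)(c2ccccc2)OC/C(CC/C=C(\C)CCC3=C(C)CCCC3(C)C)=C/C[C@@H](OC(=O)C=P(c4ccccc4)(c5ccccc5)c6ccccc6)C(=O)CO[Si](c7ccccc7)(c8ccccc8)C(C)(C)C | intermediate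
32 | (5R) bis-TBDPS butenolide (full name in step 19) | CC(C)(C)[Si](c1ccccc1)(c2ccccc2)OC/C(CC/C=C(\C)CCC3=C(C)CCCC3(C)C)=C/C[C@H]4OC(=O)C=C4CO[Si](c5ccccc5)(c6ccccc6)C(C)(C)C | intermediate
33 | (6E)-neomanoalide, (5R) | CC1=C(CC/C(C)=C/CC/C(=C\C[C@H]2OC(=O)C=C2CO)CO)C(C)(C)CCC1 | target

## Step count and risks
Total step count: 20. Longest linear sequence: 16 (steps 1–5, then 10–20). The fragment B branch runs 15 steps (6–9, then 10–20).

**Step 10 (fragment coupling).** The β-PMB-oxy aldehyde 19 may enolise or lose PMBOH before it is captured, and both partners are valuable at this point.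
- The fallback sets out from 7, keeps 19 as the partner, and comes back at 26.
- Ester 7 is treated with LiN(iPr)2 and then CBr4 (THF, −78 °C) to give the α-bromo ethyl ester F1.
- Heating this with PPh3 in toluene gives the phosphonium bromide F2, and aqueous NaOH converts that into the stabilised ylide F3.
- Its Wittig reaction with 19 in toluene at 80 °C, a neutral medium, gives the ethyl (E)-enoate F4, which iBu2AlH reduces to 26.

**Step 13 (geometry-defining elimination).** Some Z-enoate, or further loss of PMBOH to a dienoate, could appear.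
- The fallback sets out from 22 and comes back at 26. It moves the elimination to the aldehyde oxidation level, where the E isomer is the thermodynamic one.
- LiBH4/MeOH in Et2O removes the auxiliary reductively to give the 1,3-diol F5.
- TEMPO/PhI(OAc)2 oxidises only the primary alcohol to the β-hydroxy aldehyde F6.
- MsCl/Et3N forms the β-mesyloxy aldehyde F7, which loses mesylate in the same flask (E1cB) to give the (E)-enal F8. Any Z isomer is equilibrated by the amine.
- NaBH4/CeCl3·7H2O then reduces it 1,2 to 26.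

**Step 19 (butenolide annulation).** The α-hydroxy ketone 30 can enolise (racemisation), dimerise or shift its silyl group before the Wittig closure.
- The fallback sets out from 29 and comes back at 32, so 30 and 31 are bypassed.
- LiCH2CO2Et (from EtOAc and LiN(iPr)2, THF, −78 °C) adds to the ketone to give the tertiary β-hydroxy ester F9 as both C3 epimers.
- DDQ removes the PMB group to give the dihydroxy ester F10, which closes with catalytic PPTS to the β-hydroxy-γ-lactone F11.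
- MsCl with excess Et3N gives the tertiary mesylate F12, and its E1cB elimination toward the acidic C2 hydrogens delivers 32.

Further compounds
F1 | step 10 | α-bromo ethyl ester, ethyl (5E)-2-bromo-6-methyl-8-(2,6,6-trimethylcyclohex-1-en-1-yl)oct-5-enoate (racemic) | CCOC(=O)C(Br)CC/C=C(\C)CCC1=C(C)CCCC1(C)C
F2 | step 10 | phosphonium bromide from F1 and PPh3 | CCOC(=O)C(CC/C=C(\C)CCC1=C(C)CCCC1(C)C)[P+](c2ccccc2)(c3ccccc3)c4ccccc4.[Br-]
F3 | step 10 | stabilised ylide, ethyl (5E)-6-methyl-2-(triphenylphosphoranylidene)-8-(2,6,6-trimethylcyclohex-1-en-1-yl)oct-5-enoate | CCOC(=O)C(CC/C=C(\C)CCC1=C(C)CCCC1(C)C)=P(c2ccccc2)(c3ccccc3)c4ccccc4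
F4 | step 10 | ethyl (E)-enoate, ethyl ester analogue of 25 | CCOC(=O)/C(CC/C=C(\C)CCC1=C(C)CCCC1(C)C)=C/C[C@@H](OCc2ccc(OC)cc2)[C@@H]3COC(C)(C)O3
F5 | step 13 | 1,3-diol from reductive removal of the auxiliary | OC[C@@H](CC/C=C(\C)CCC1=C(C)CCCC1(C)C)[C@H](O)C[C@@H](OCc2ccc(OC)cc2)[C@@H]3COC(C)(C)O3
F6 | step 13 | β-hydroxy aldehyde | O=C[C@@H](CC/C=C(\C)CCC1=C(C)CCCC1(C)C)[C@H](O)C[C@@H](OCc2ccc(OC)cc2)[C@@H]3COC(C)(C)O3
F7 | step 13 | β-mesyloxy aldehyde | O=C[C@@H](CC/C=C(\C)CCC1=C(C)CCCC1(C)C)[C@H](OS(C)(=O)=O)C[C@@H](OCc2ccc(OC)cc2)[C@@H]3COC(C)(C)O3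
F8 | step 13 | (E)-enal | O=C/C(CC/C=C(\C)CCC1=C(C)CCCC1(C)C)=C/C[C@@H](OCc2ccc(OC)cc2)[C@@H]3COC(C)(C)O3
F9 | step 19 | tertiary β-hydroxy ester (both C3 epimers) | CC(C)(C)[Si](c1ccccc1)(c2ccccc2)OC/C(CC/C=C(\C)CCC3=C(C)CCCC3(C)C)=C/C[C@@H](OCc4ccc(OC)cc4)C(O)(CC(=O)OCC)CO[Si](c5ccccc5)(c6ccccc6)C(C)(C)C
F10 | step 19 | dihydroxy ester | CC(C)(C)[Si](c1ccccc1)(c2ccccc2)OC/C(CC/C=C(\C)CCC3=C(C)CCCC3(C)C)=C/C[C@@H](O)C(O)(CC(=O)OCC)CO[Si](c4ccccc4)(c5ccccc5)C(C)(C)C
F11 | step 19 | β-hydroxy-γ-lactone | CC(C)(C)[Si](c1ccccc1)(c2ccccc2)OC/C(CC/C=C(\C)CCC3=C(C)CCCC3(C)C)=C/C[C@H]4OC(=O)CC4(O)CO[Si](c5ccccc5)(c6ccccc6)C(C)(C)C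
F12 | step 19 | tertiary mesylate | CC(C)(C)[Si](c1ccccc1)(c2ccccc2)OC/C(CC/C=C(\C)CCC3=C(C)CCCC3(C)C)=C/C[C@H]4OC(=O)CC4(OS(C)(=O)=O)CO[Si](c5ccccc5)(c6ccccc6)C(C)(C)C
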